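**Retrosynthetic overview**
1. Target ⇒ late acylation of 8β-OH with (2Z)-4-acetoxy-2-methylbut-2-enoic acid (from 3-methylfuran-2(5H)-one) after opening an α-methylene 8,12-γ-lactone.
2. 8,12-Lactone ⇒ iodolactonisation of a C7 acetic acid that an Ireland–Claisen shift carries over from a 9β-acetate; C10 vinyl ⇒ lactol + Wittig.
3. 9β-OAc and 6α-O ⇒ one palladium-catalysed 1,4-acetoxylactonisation of a cyclohexa-1,3-diene by its own C1 carboxylate.
4. Diene, C5 side chain and absolute configuration ⇒ enantioselective desymmetrising Heck cyclisation of an achiral cyclohexa-1,4-diene 2-bromoallyl ester, itself from Birch reductive methylation of benzoic acid.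
5. Ring order: the carbocycle comes from the arene; then three temporary lactones in turn (1,15-δ → 1,6-γ → 8,12-γ), all opened again.

Convention: elemane locants are used for all intermediates (C10 = quaternary ring carbon with CH3 C14 and C1; ring C9, C8, C7, C6, C5; C4(=C3)–C15 on C5; C11(=C13)–C12 on C7); β = face of the C14 methyl, α = opposite face; TBS = tert-butyldimethylsilyl, TES = triethylsilyl, PMB = 4-methoxybenzyl.
Assumption: (R)-BINAP is taken to give the enantiomer drawn in step 3; if it gives the antipode, (S)-BINAP is used and nothing else changes.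

Step 1
Reactants: 1 benzoic acid
Product: 3 1-methylcyclohexa-2,5-diene-1-carboxylic acid, via Birch dianion 2 (not isolated)
Conditions: Li (3.2 equiv), NH3(l)/THF, −78 °C; MeI (excess), −78 °C to rt; aq. HCl
Reagents that add atoms: iodomethane, CI
Why: Birch reduction of the benzoate gives the cross-conjugated dienediolate, which is C-methylated at the ipso carbon (Birch reductive alkylation), so C10 becomes quaternary in a still achiral 1,4-diene whose two ring alkenes are enantiotopic.

Step 2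
Reactants: 3 1-methylcyclohexa-2,5-diene-1-carboxylic acid
Product: 4 2-bromoprop-2-en-1-yl 1-methylcyclohexa-2,5-diene-1-carboxylate
Conditions: 2,3-dibromopropene (1.2 equiv), K2CO3, DMF, rt
Reagents that add atoms: 2,3-dibromoprop-1-ene, C=C(Br)CBr
Why: SN2 O-alkylation of the carboxylate at the allylic (not the vinylic) bromide attaches the three-carbon tether that becomes C3, C4 and C15, and no stereocentre is formed.

Step 3
Reactants: 4 2-bromoprop-2-en-1-yl 1-methylcyclohexa-2,5-diene-1-carboxylate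
Product: 5 (4aR,8aR)-8a-methyl-4-methylidene-3,4,4a,8a-tetrahydro-1H-isochromen-1-one (cis-fused 1,15-lactone; C1 and C4 both α)
Conditions: Pd2(dba)3 (5 mol %), (R)-BINAP (12 mol %), Ag3PO4 (1.5 equiv), N-methylpyrrolidone, 70 °C
Reagents that add atoms: none
Why: Enantioselective desymmetrising intramolecular Heck reaction, in which zerovalent palladium inserts into the vinyl bromide, the silver salt opens the cationic pathway where the BINAP ligand chooses one of the two enantiotopic ring alkenes (absolute configuration of C10), 6-exo syn-carbopalladation through the short tether can only place C4 on the face of C1 (C5 cis to C1), and syn β-hydride elimination toward C7 leaves the conjugated diene.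

Step 4
Reactants: 5 cis-fused diene lactone
Product: 8 6-[3-(TBS-oxy)prop-1-en-2-yl]-1-methylcyclohexa-2,4-diene-1-carboxylic acid (CO2H/side chain cis; both α), via lithium hydroxy carboxylate 6 (not isolated), via bis-silyl derivative 7 (not isolated)
Conditions: LiOH·H2O (1.5 equiv), THF/H2O, 0 °C to rt; evaporate; TBSCl (3 equiv), imidazole, DMF, rt; K2CO3, MeOH/H2O, 0 °C; pH 4 buffer
Reagents that add atoms: lithium hydroxide, [Li+].[OH-]; tert-butyl(chloro)dimethylsilane, CC(C)(C)[Si](C)(C)Cl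
Why: Saponification (acyl–oxygen cleavage) frees the C1 carboxylate needed as an internal nucleophile and the C15 hydroxyl, which is silylated while the silyl ester formed alongside is cleaved selectively, and no stereocentre is touched.

Step 5
Reactants: 8 diene acid
Product: 9 2-acetoxy-1-methyl-8-[3-(TBS-oxy)prop-1-en-2-yl]-6-oxabicyclo[3.2.1]oct-3-en-7-one (1,6α-lactone; 9β-OAc; C5 side chain α)
Conditions: Pd(OAc)2 (5 mol %), p-benzoquinone (2 equiv), acetone/AcOH (4:1), no chloride, rt
Reagents that add atoms: acetic acid, CC(=O)O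
Why: Palladium-catalysed 1,4-oxylactonisation of a conjugated diene with benzoquinone as reoxidant, in which divalent palladium binds the diene on the β face, the C1 carboxylate attacks C6 anti to the metal (bridged five-membered lactone, so O6 is α and cis to C1), and without chloride the π-allylpalladium transfers a coordinated acetate from the metal face to C9, setting the 9β-acetate trans to O6.

Step 6
Reactants: 9 bridged lactone allylic acetate
Product: 12 2-{1-methyl-7-oxo-8-[3-(TBS-oxy)prop-1-en-2-yl]-6-oxabicyclo[3.2.1]oct-2-en-4-yl}acetic acid (7β-CH2CO2H), via silyl ketene acetal 10 (not isolated), via trimethylsilyl ester 11 (not isolated)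
Conditions: LiN(iPr)2 (1.3 equiv), Me3SiCl/Et3N, THF, −78 °C; then 60 °C; aq. NH4Cl
Reagents that add atoms: none
Why: Ireland–Claisen rearrangement, in which only the acetate can enolise (the lactone has no α-hydrogen) and the suprafacial [3,3] shift of its silyl ketene acetal across the pseudo-axial C9–O bond delivers C11–C12 to C7 on the same β face while the alkene moves to C8=C9.

Step 7
Reactants: 12 lactone acid
Product: 14 2-{7-hydroxy-1-methyl-8-[3-(TBS-oxy)prop-1-en-2-yl]-6-oxabicyclo[3.2.1]oct-2-en-4-yl}acetic acid (lactol; C1 epimers), via lithium carboxylate 13 (not isolated)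
Conditions: LiN(SiMe3)2 (1.0 equiv), THF, −78 °C; iBu2AlH (1.5 equiv), CH2Cl2, −78 °C; aq. KNaC4H4O6, then 1 M HCl to pH 4
Reagents that add atoms: none
Why: Partial reduction of a lactone to a lactol, in which the acid is first stored as its lithium carboxylate that iBu2AlH does not reduce at −78 °C, so hydride adds only to the strained bridged lactone carbonyl; the ring stereocentres are untouched and the lactol carbon is an inconsequential epimer mixture.

Step 8
Reactants: 14 lactol acid
Product: 17 2-{4-ethenyl-4-methyl-5-[3-(TBS-oxy)prop-1-en-2-yl]-6-(TES-oxy)cyclohex-2-en-1-yl}acetic acid (7β-CH2CO2H; 6α-OTES; 5α side chain; 10α-vinyl), via dipotassium alkoxide carboxylate 15 (not isolated), via triethylsilyl ester 16 (not isolated)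
Conditions: Ph3PCH3Br (5 equiv), KOtBu (5 equiv), THF, 0 °C to rt; Et3SiCl (3 equiv), 0 °C; K2CO3, MeOH/H2O, 0 °C; pH 4 buffer
Reagents that add atoms: methyltriphenylphosphonium bromide, C[P+](c1ccccc1)(c1ccccc1)c1ccccc1.[Br-]; chlorotriethylsilane, CC[Si](Cl)(CC)CC
Why: Wittig methylenation of the aldehyde in equilibrium with the deprotonated lactol turns C1 into the C10 vinyl group and releases the 6α-alkoxide, which is silylated in the same flask (the silyl ester also formed is cleaved on work-up), and since no bond to C10 or C6 is broken both keep their configuration.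

Step 9
Reactants: 17 cyclohexenyl acetic acid
Product: 18 6-ethenyl-7-iodo-6-methyl-5-[3-(TBS-oxy)prop-1-en-2-yl]-4-(TES-oxy)hexahydro-1-benzofuran-2(3H)-one (cis-fused 8β,12-lactone; 9α-I)
Conditions: I2 (3 equiv), NaHCO3, MeCN/H2O, 0 °C to rt, dark
Reagents that add atoms: iodine, II
Why: Iodolactonisation, in which (the ring now being unlocked) the C12 carboxylate attacks C8 of the reversibly formed iodonium ion 5-exo from its own β face, so the γ-lactone is necessarily cis-fused (8β-O cis to the C7 chain) with iodine anti at C9, the only five-membered outcome available.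

Step 10
Reactants: 18 iodolactone
Product: 19 6-ethenyl-6-methyl-5-[3-(TBS-oxy)prop-1-en-2-yl]-4-(TES-oxy)hexahydro-1-benzofuran-2(3H)-one (cis-fused 8β,12-lactone; C9 = CH2)
Conditions: Bu3SnH (3 equiv, 0.5 M), (PhSe)2 (5 mol %), Et3B/air, toluene, −78 °C
Reagents that add atoms: none
Why: Radical chain dehalogenation, in which the C9 radical is reduced by the stannane and the much faster selenol made in situ, which at −78 °C outruns the 1,2-vinyl shift from C10, so C9 ends as CH2 and no stereocentre changes.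

Step 11
Reactants: 19 γ-lactone
Product: 22 6-ethenyl-6-methyl-3-methylidene-5-[3-(TBS-oxy)prop-1-en-2-yl]-4-(TES-oxy)hexahydro-1-benzofuran-2(3H)-one, via Mannich base 20 (not isolated), via trimethylammonium iodide 21 (not isolated)
Conditions: LiN(iPr)2 (1.2 equiv), THF, −78 °C; [Me2N=CH2]I (2 equiv), −78 °C to rt; MeI, MeOH, rt; aq. NaHCO3, CH2Cl2
Reagents that add atoms: N,N-dimethylmethyleneiminium iodide, C=[N+](C)C.[I-]
Why: α-Methylenation of the lactone by Mannich reaction of its lithium enolate with the iminium salt, N-methylation and base-induced elimination of trimethylamine installs C11=C13, with C7 and C8 not involved and the transient C11 stereocentre removed.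

Step 12
Reactants: 22 α-methylene lactone
Product: 24 4-methoxybenzyl 2-{4-ethenyl-6-hydroxy-4-methyl-3-[3-(TBS-oxy)prop-1-en-2-yl]-2-(TES-oxy)cyclohexyl}prop-2-enoate (8β-OH; 6α-OTES; ring configuration as in the target), via lithium hydroxy carboxylate 23 (not isolated)
Conditions: LiOH·H2O (1.2 equiv), THF/H2O, 0 °C; evaporate; 4-methoxybenzyl chloride (1.5 equiv), Bu4NI (cat.), DMF, rt
Reagents that add atoms: lithium hydroxide, [Li+].[OH-]; 4-methoxybenzyl chloride, COc1ccc(CCl)cc1
Why: Saponification of the only carbonyl group releases the 8β-hydroxyl and the C12 carboxylate, which is O-alkylated as its salt (SN2) before any acidification so that the cis γ-hydroxy acid cannot close again, and C8 keeps its configuration.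

Step 13
Reactants: 25 3-methylfuran-2(5H)-one
Product: 29 (2Z)-4-acetoxy-2-methylbut-2-enoic acid, via potassium hydroxy enoate 26 (not isolated), via hydroxy silyl ester 27 (not isolated), via acetoxy silyl ester 28 (not isolated)
Conditions: KOH (1.0 equiv), H2O/MeOH, rt; evaporate; TBSCl (1.05 equiv), DMF, 0 °C; Ac2O, pyridine, DMAP (cat.), 0 °C; AcOH/THF/H2O, rt
Reagents that add atoms: potassium hydroxide, [K+].[OH-]; acetic anhydride, CC(=O)OC(C)=O
Why: Saponification opens the butenolide without touching the ring-locked (Z) alkene, the carboxylate is masked as a silyl ester so that acetylation of the primary hydroxyl cannot trigger relactonisation, and mild aqueous acid then frees the acid with the (Z) geometry inherited from the ring.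

Step 14
Reactants: 24 hydroxy PMB ester; 29 (2Z)-4-acetoxy-2-methylbut-2-enoic acid
Product: 31 4-methoxybenzyl ester 6-O-TES 15-O-TBS derivative of the target (8β-O-acyl), via mixed trichlorobenzoic anhydride 30 (not isolated)
Conditions: 29 (2 equiv), 2,4,6-trichlorobenzoyl chloride (2 equiv), Et3N (2.2 equiv), toluene, rt; then 24, toluene, 60 °C (no DMAP)
Reagents that add atoms: 29 (2Z)-4-acetoxy-2-methylbut-2-enoic acid, OC(=O)/C(C)=C\COC(C)=O
Why: Yamaguchi esterification, in which the preformed mixed 2,4,6-trichlorobenzoic anhydride acylates the only free hydroxyl (8β-OH) with retention at C8 and the absence of a nucleophilic pyridine catalyst avoids addition–elimination isomerisation of the (Z)-enoate.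

Step 15
Reactants: 31 fully protected ester
Product: 32 2-[(1S,2R,3S,4S,6R)-6-{[(2Z)-4-acetoxy-2-methylbut-2-enoyl]oxy}-4-ethenyl-2-hydroxy-3-(3-hydroxyprop-1-en-2-yl)-4-methylcyclohexyl]prop-2-enoic acid
Conditions: CF3CO2H/CH2Cl2/H2O (3:6:1), 0 °C to rt; pH 4 work-up
Reagents that add atoms: none
Why: Global acidolysis (SN1 cleavage of the 4-methoxybenzyl ester and protodesilylation of both silyl ethers) frees the acid and the two hydroxyls while the acetate and enoate esters survive aqueous acid, no stereocentre is involved, and the 6α-hydroxyl being trans to the C7 side chain disfavours lactonisation.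

**Compound list**
1 | benzoic acid | OC(=O)c1ccccc1 | starting material
2 | dilithium (cyclohexa-2,5-dien-1-ylidene)methanediolate (Birch dianion) | [Li+].[Li+].[O-]C([O-])=C1C=CCC=C1 | intermediate
3 | 1-methylcyclohexa-2,5-diene-1-carboxylic acid (achiral) | CC1(C(=O)O)C=CCC=C1 | intermediate
4 | 2-bromoprop-2-en-1-yl 1-methylcyclohexa-2,5-diene-1-carboxylate (achiral) | CC1(C(=O)OCC(Br)=C)C=CCC=C1 | intermediate
5 | (4aR,8aR)-8a-methyl-4-methylidene-3,4,4a,8a-tetrahydro-1H-isochromen-1-one (cis-fused; C1 and C4 α) | O=C2[C@]1(C)C=CC=C[C@@H]1C(=C)CO2 | intermediate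
6 | lithium 6-(3-hydroxyprop-1-en-2-yl)-1-methylcyclohexa-2,4-diene-1-carboxylate (carboxylate and side chain cis) | [Li+].[O-]C(=O)[C@]1(C)C=CC=C[C@@H]1C(=C)CO | intermediate
7 | TBS ester of 8 (TBS ether and TBS ester) | CC(C)(C)[Si](C)(C)OC(=O)[C@]1(C)C=CC=C[C@@H]1C(=C)CO[Si](C)(C)C(C)(C)C | intermediate
8 | 6-[3-(TBS-oxy)prop-1-en-2-yl]-1-methylcyclohexa-2,4-diene-1-carboxylic acid (CO2H and side chain cis, both α) | OC(=O)[C@]1(C)C=CC=C[C@@H]1C(=C)CO[Si](C)(C)C(C)(C)C | intermediate
9 | 2-acetoxy-1-methyl-8-[3-(TBS-oxy)prop-1-en-2-yl]-6-oxabicyclo[3.2.1]oct-3-en-7-one (1,6α-lactone; 9β-OAc; C5 side chain α) | O=C2[C@]1(C)[C@@H](OC(C)=O)C=C[C@H](O2)[C@@H]1C(=C)CO[Si](C)(C)C(C)(C)C | intermediate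
10 | trimethylsilyl ketene acetal of 9 | O=C2[C@]1(C)[C@@H](OC(=C)O[Si](C)(C)C)C=C[C@H](O2)[C@@H]1C(=C)CO[Si](C)(C)C(C)(C)C | intermediate
11 | trimethylsilyl ester of 12 | O=C2[C@]1(C)C=C[C@@H](CC(=O)O[Si](C)(C)C)[C@H](O2)[C@@H]1C(=C)CO[Si](C)(C)C(C)(C)C | intermediate
12 | 2-{1-methyl-7-oxo-8-[3-(TBS-oxy)prop-1-en-2-yl]-6-oxabicyclo[3.2.1]oct-2-en-4-yl}acetic acid (1,6α-lactone; 7β-CH2CO2H) | O=C2[C@]1(C)C=C[C@@H](CC(=O)O)[C@H](O2)[C@@H]1C(=C)CO[Si](C)(C)C(C)(C)C | intermediate
13 | lithium salt of 12 | [Li+].O=C2[C@]1(C)C=C[C@@H](CC(=O)[O-])[C@H](O2)[C@@H]1C(=C)CO[Si](C)(C)C(C)(C)C | intermediate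
14 | 2-{7-hydroxy-1-methyl-8-[3-(TBS-oxy)prop-1-en-2-yl]-6-oxabicyclo[3.2.1]oct-2-en-4-yl}acetic acid (lactol, both C1 epimers) | OC2[C@]1(C)C=C[C@@H](CC(=O)O)[C@H](O2)[C@@H]1C(=C)CO[Si](C)(C)C(C)(C)C | intermediate
15 | dipotassium salt of 2-{4-ethenyl-6-hydroxy-4-methyl-5-[3-(TBS-oxy)prop-1-en-2-yl]cyclohex-2-en-1-yl}acetic acid (6α-alkoxide and carboxylate) | [K+].[K+].C=C[C@]1(C)C=C[C@@H](CC(=O)[O-])[C@H]([O-])[C@@H]1C(=C)CO[Si](C)(C)C(C)(C)C | intermediate
16 | triethylsilyl ester of 17 | C=C[C@]1(C)C=C[C@@H](CC(=O)O[Si](CC)(CC)CC)[C@H](O[Si](CC)(CC)CC)[C@@H]1C(=C)CO[Si](C)(C)C(C)(C)C | intermediate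
17 | 2-{4-ethenyl-4-methyl-5-[3-(TBS-oxy)prop-1-en-2-yl]-6-(TES-oxy)cyclohex-2-en-1-yl}acetic acid (7β-CH2CO2H; 6α-OTES; 5α side chain; 10α-vinyl) | C=C[C@]1(C)C=C[C@@H](CC(=O)O)[C@H](O[Si](CC)(CC)CC)[C@@H]1C(=C)CO[Si](C)(C)C(C)(C)C | intermediate
18 | 6-ethenyl-7-iodo-6-methyl-5-[3-(TBS-oxy)prop-1-en-2-yl]-4-(TES-oxy)hexahydro-1-benzofuran-2(3H)-one (cis-fused 8β,12-lactone; 9α-I) | C=C[C@]1(C)[C@H](I)[C@@H](OC(=O)C2)[C@@H]2[C@H](O[Si](CC)(CC)CC)[C@@H]1C(=C)CO[Si](C)(C)C(C)(C)C | intermediate
19 | 6-ethenyl-6-methyl-5-[3-(TBS-oxy)prop-1-en-2-yl]-4-(TES-oxy)hexahydro-1-benzofuran-2(3H)-one (cis-fused 8β,12-lactone) | C=C[C@]1(C)C[C@@H](OC(=O)C2)[C@@H]2[C@H](O[Si](CC)(CC)CC)[C@@H]1C(=C)CO[Si](C)(C)C(C)(C)C | intermediate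
20 | 3-[(dimethylamino)methyl] derivative of 19 (Mannich base, C11 epimers) | C=C[C@]1(C)C[C@@H](OC(=O)C2CN(C)C)[C@@H]2[C@H](O[Si](CC)(CC)CC)[C@@H]1C(=C)CO[Si](C)(C)C(C)(C)C | intermediate
21 | N-methyl ammonium iodide of 20 | [I-].C=C[C@]1(C)C[C@@H](OC(=O)C2C[N+](C)(C)C)[C@@H]2[C@H](O[Si](CC)(CC)CC)[C@@H]1C(=C)CO[Si](C)(C)C(C)(C)C | intermediate
22 | 6-ethenyl-6-methyl-3-methylidene-5-[3-(TBS-oxy)prop-1-en-2-yl]-4-(TES-oxy)hexahydro-1-benzofuran-2(3H)-one (cis-fused α-methylene 8β,12-lactone) | C=C[C@]1(C)C[C@@H](OC(=O)C2=C)[C@@H]2[C@H](O[Si](CC)(CC)CC)[C@@H]1C(=C)CO[Si](C)(C)C(C)(C)C | intermediate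
23 | lithium 2-{4-ethenyl-6-hydroxy-4-methyl-3-[3-(TBS-oxy)prop-1-en-2-yl]-2-(TES-oxy)cyclohexyl}prop-2-enoate (8β-OH) | [Li+].C=C[C@]1(C)C[C@@H](O)[C@@H](C(=C)C(=O)[O-])[C@H](O[Si](CC)(CC)CC)[C@@H]1C(=C)CO[Si](C)(C)C(C)(C)C | intermediate
24 | 4-methoxybenzyl 2-{4-ethenyl-6-hydroxy-4-methyl-3-[3-(TBS-oxy)prop-1-en-2-yl]-2-(TES-oxy)cyclohexyl}prop-2-enoate (8β-OH; 6α-OTES) | C=C[C@]1(C)C[C@@H](O)[C@@H](C(=C)C(=O)OCc2ccc(OC)cc2)[C@H](O[Si](CC)(CC)CC)[C@@H]1C(=C)CO[Si](C)(C)C(C)(C)C | intermediate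
25 | 3-methylfuran-2(5H)-one | CC1=CCOC1=O | starting material
26 | potassium (2Z)-4-hydroxy-2-methylbut-2-enoate | [K+].[O-]C(=O)/C(C)=C\CO | intermediate
27 | tert-butyldimethylsilyl (2Z)-4-hydroxy-2-methylbut-2-enoate | CC(C)(C)[Si](C)(C)OC(=O)/C(C)=C\CO | intermediate
28 | tert-butyldimethylsilyl (2Z)-4-acetoxy-2-methylbut-2-enoate | CC(C)(C)[Si](C)(C)OC(=O)/C(C)=C\COC(C)=O | intermediate
29 | (2Z)-4-acetoxy-2-methylbut-2-enoic acid | OC(=O)/C(C)=C\COC(C)=O | intermediate
30 | (2Z)-4-acetoxy-2-methylbut-2-enoic 2,4,6-trichlorobenzoic anhydride | O=C(OC(=O)/C(C)=C\COC(C)=O)c1c(Cl)cc(Cl)cc1Cl | intermediate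
31 | 4-methoxybenzyl ester, 6-O-TES, 15-O-TBS derivative of the target | C=C[C@]1(C)C[C@@H](OC(=O)/C(C)=C\COC(C)=O)[C@@H](C(=C)C(=O)OCc2ccc(OC)cc2)[C@H](O[Si](CC)(CC)CC)[C@@H]1C(=C)CO[Si](C)(C)C(C)(C)C | intermediate
32 | 2-[(1S,2R,3S,4S,6R)-6-{[(2Z)-4-acetoxy-2-methylbut-2-enoyl]oxy}-4-ethenyl-2-hydroxy-3-(3-hydroxyprop-1-en-2-yl)-4-methylcyclohexyl]prop-2-enoic acid | C=C[C@]1(C)C[C@@H](OC(=O)/C(C)=C\COC(C)=O)[C@@H](C(=C)C(=O)O)[C@H](O)[C@@H]1C(=C)CO | target

**Totals**
Total step count: 15 (14 in the main line plus step 13 for the side-chain acid). Longest linear sequence: 14 steps (steps 1–12, 14, 15).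

**Three steps most likely to fail, with fallbacks**

Step 3 (desymmetrising Heck through an ester tether). Zerovalent palladium may ionise the allylic ester, or the alkenylpalladium may lose the carboxylate, and the enantioselectivity is untested on this tether. The fallback changes the tether to an acetal and sets out from 3. LiAlH4 reduction gives (1-methylcyclohexa-2,5-dien-1-yl)methanol F1, and Dess–Martin oxidation gives 1-methylcyclohexa-2,5-diene-1-carbaldehyde F2. Acetalisation with 2-bromoprop-2-en-1-ol (pyridinium p-toluenesulfonate, benzene, water removal) gives the bis(2-bromoallyl) acetal F3. The same Pd2(dba)3/(R)-BINAP/Ag3PO4 Heck desymmetrisation, now on a 2-bromoallyl ether that cannot ionise, gives the cis-fused cyclic mixed acetal F4 (acetal epimers are irrelevant). Aqueous AcOH/THF releases the lactol F5, and Ag2CO3 on Celite (benzene, reflux) oxidises it to lactone 5, where the route is rejoined.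

Step 5 (palladium 1,4-acetoxylactonisation). The acetate may go to C7 instead of C9 or enter on the wrong face, or the diene acid may aromatise by decarboxylation. The fallback replaces the metal step by a selenium relay and sets out from 8. PhSeCl (CH2Cl2, −78 °C) gives, by anti addition, the 7β-phenylseleno 1,6α-lactone F6. H2O2/pyridine gives the allylic selenoxide, whose suprafacial [2,3]-sigmatropic shift moves oxygen to C9 on the β face and, after hydrolysis of the selenenate, leaves the 9β-hydroxy 1,6α-lactone F7. Ac2O/DMAP/pyridine then gives 9, where the route is rejoined.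

Step 14 (acylation of the hindered 8β-OH in a cis γ-hydroxy ester with a (Z)-enoic acid). Heating with amine may relactonise 24, and the activated (Z)-acid may isomerise or deconjugate. The fallback builds the (Z)-enoate on the substrate and sets out from 24. Carbodiimide coupling (N,N'-dicyclohexylcarbodiimide, DMAP cat., CH2Cl2, 0 °C) with 2-[bis(2,2,2-trifluoroethoxy)phosphoryl]propanoic acid, which has no alkene to isomerise, gives the 8β-O-phosphonopropanoate F8. Still–Gennari olefination (KN(SiMe3)2, 18-crown-6, THF, −78 °C, then 2-oxoethyl acetate) forms the (Z)-trisubstituted enoate directly and gives 31, where the route is rejoined.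

Further compounds
F1 | step 3 | (1-methylcyclohexa-2,5-dien-1-yl)methanol | CC1(CO)C=CCC=C1
F2 | step 3 | 1-methylcyclohexa-2,5-diene-1-carbaldehyde | CC1(C=O)C=CCC=C1
F3 | step 3 | bis(2-bromoprop-2-en-1-yl) acetal of 1-methylcyclohexa-2,5-diene-1-carbaldehyde | CC1(C(OCC(Br)=C)OCC(Br)=C)C=CCC=C1
F4 | step 3 | 1-(2-bromoprop-2-en-1-yloxy)-8a-methyl-4-methylidene-3,4,4a,8a-tetrahydro-1H-isochromene (cis-fused, acetal epimers) | C=C(Br)COC2[C@]1(C)C=CC=C[C@@H]1C(=C)CO2
F5 | step 3 | 8a-methyl-4-methylidene-3,4,4a,8a-tetrahydro-1H-isochromen-1-ol (cis-fused lactol) | OC2[C@]1(C)C=CC=C[C@@H]1C(=C)CO2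
F6 | step 5 | 1-methyl-4-(phenylselanyl)-8-[3-(TBS-oxy)prop-1-en-2-yl]-6-oxabicyclo[3.2.1]oct-2-en-7-one (7β-SePh; 1,6α-lactone) | O=C2[C@]1(C)C=C[C@@H]([Se]c3ccccc3)[C@H](O2)[C@@H]1C(=C)CO[Si](C)(C)C(C)(C)C
F7 | step 5 | 2-hydroxy-1-methyl-8-[3-(TBS-oxy)prop-1-en-2-yl]-6-oxabicyclo[3.2.1]oct-3-en-7-one (9β-OH; 1,6α-lactone) | O=C2[C@]1(C)[C@@H](O)C=C[C@H](O2)[C@@H]1C(=C)CO[Si](C)(C)C(C)(C)C
F8 | step 14 | 8β-O-{2-[bis(2,2,2-trifluoroethoxy)phosphoryl]propanoyl} derivative of 24 | C=C[C@]1(C)C[C@@H](OC(=O)C(C)P(=O)(OCC(F)(F)F)OCC(F)(F)F)[C@@H](C(=C)C(=O)OCc2ccc(OC)cc2)[C@H](O[Si](CC)(CC)CC)[C@@H]1C(=C)CO[Si](C)(C)C(C)(C)C
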